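**Plan**

1. Numbering used throughout: ring A = C1–C5, spiro atom C6, ring B = C7–C11. The retrosynthesis first removes the C3 hydroxyl (ketone reduction) and the C4 bromine (α′-bromination), which leads back to a spiro enone (C3 ketone, C1=C2).
2. Ring A of that enone is cut at C1=C2 and at C4–C5 together. C2–C3–C4 is an acetone unit, and what remains is ring B carrying an acetyl group (C1) and a 2-chloropropan-2-yl group (C5) on the same quaternary carbon C6. This 1,3-pair of electrophilic carbons across C6 (ketone carbon and tertiary C–Cl) is the feature that allows one [3+3] annulation with an acetone α,α′-dianion equivalent.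
3. Forward order: acyclic quaternary α-cyano ester, then ring B by ozonolysis and aldol condensation, then the vinyl bromide by reductive enol triflation and triflate/bromide exchange, then nitrile and ester turned into acetyl and CMe2Cl, then ring A by the [3+3] annulation, then bromination at C4 and reduction at C3.
4. Stereochemistry: C6 comes from a catalytic asymmetric phase-transfer allylation and stays quaternary throughout. C4 comes from face-selective bromination of the ring-A dienolate under control of ring B. C3 comes from a catalyst-controlled Corey–Bakshi–Shibata reduction.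

Key step: step 11

Assumption: the sense of induction of the phase-transfer catalyst in step 2 is assigned by analogy with other α-alkyl α-cyano esters; the catalyst enantiomer that gives (S)-5 is the one used.

**Step 1**
Reactants: 1 (tert-butyl cyanoacetate), 2 (1-bromobutan-2-one)
Product: 3 tert-butyl 2-cyano-4-oxohexanoate (racemic)
Conditions: K2CO3, NaI (cat.), acetone, 0 → 23 °C, twofold excess of 1
Reagents that add atoms: none
Why: SN2 alkylation of the doubly stabilised cyanoacetate carbanion by the α-bromo ketone, with the excess of 1 and the mild base limiting double alkylation and cyclisation of the γ-keto nitrile.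

**Step 2**
Reactants: 3 (tert-butyl 2-cyano-4-oxohexanoate), 4 (allyl bromide)
Product: 5 tert-butyl (2S)-2-cyano-4-oxo-2-(prop-2-en-1-yl)hexanoate
Conditions: chiral N-spiro bis(binaphthyl)ammonium bromide bearing 3,4,5-trifluorophenyl groups (2 mol %), K2CO3 (50 % aq.), toluene, –20 °C
Reagents that add atoms: none
Why: Asymmetric phase-transfer C-allylation of an α-alkyl α-cyano ester, in which the chiral ammonium cation forms a tight ion pair with the prochiral enolate and leaves one face open to allyl bromide, so that the quaternary stereocentre (the later spiro atom C6) is set by the catalyst.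

**Step 3**
Reactants: 5 (tert-butyl (2S)-2-cyano-4-oxo-2-(prop-2-en-1-yl)hexanoate)
Product: 7 tert-butyl (2S)-2-cyano-4-oxo-2-(2-oxoethyl)hexanoate, via ozonide 6 (not isolated)
Conditions: O3, CH2Cl2, –78 °C; then Me2S, –78 → 23 °C
Reagents that add atoms: ozone, [O-][O+]=O
Why: Ozonolysis with reductive work-up cleaves only the terminal alkene and unmasks the CH2CHO arm, while ketone, nitrile, ester and the quaternary centre are untouched.

**Step 4**
Reactants: 7 (tert-butyl (2S)-2-cyano-4-oxo-2-(2-oxoethyl)hexanoate)
Product: 9 tert-butyl (1S)-1-cyano-4-methyl-3-oxocyclohex-4-ene-1-carboxylate, via ketol 8 (not isolated)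
Conditions: pyrrolidine (20 mol %), AcOH (20 mol %), toluene, 60 °C
Reagents that add atoms: none
Why: Intramolecular aldol condensation (6-(enolendo)-exo-trig) of the ethyl ketone α-carbon onto the aldehyde, in which every other enolisable position could only close a four-membered ring, so ring B should form as one regioisomer with the methyl group on the α-carbon of the enone.

**Step 5**
Reactants: 9 (tert-butyl (1S)-1-cyano-4-methyl-3-oxocyclohex-4-ene-1-carboxylate)
Product: 11 tert-butyl (1S)-1-cyano-4-methyl-3-[(trifluoromethanesulfonyl)oxy]cyclohex-3-ene-1-carboxylate, via lithium enolate 10 (not isolated)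
Conditions: LiBH(s-Bu)3 (1.05 equiv), THF, –78 °C; then PhNTf2, –78 → 0 °C
Reagents that add atoms: N-phenylbis(trifluoromethanesulfonimide), FC(F)(F)S(=O)(=O)N(c1ccccc1)S(=O)(=O)C(F)(F)F
Why: Conjugate hydride reduction of the α-methyl enone gives the tetrasubstituted enolate regiospecifically and O-triflation traps it, which fixes the ring-B double bond between the future C8 and C9.

**Step 6**
Reactants: 11 (tert-butyl (1S)-1-cyano-4-methyl-3-[(trifluoromethanesulfonyl)oxy]cyclohex-3-ene-1-carboxylate)
Product: 12 tert-butyl (1S)-3-bromo-1-cyano-4-methylcyclohex-3-ene-1-carboxylate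
Conditions: Ni(cod)2 (10 mol %), LiBr (3 equiv), DMA/THF, 23 °C
Reagents that add atoms: lithium bromide, [Li+].[Br-]
Why: Nickel-catalysed exchange of an enol triflate for bromide (oxidative addition of zerovalent nickel to the C–O bond, anion exchange, reductive elimination) keeps the alkene position and tolerates nitrile and ester.

**Step 7**
Reactants: 12 (tert-butyl (1S)-3-bromo-1-cyano-4-methylcyclohex-3-ene-1-carboxylate)
Product: 14 1-[(1R)-3-bromo-1-(2-hydroxypropan-2-yl)-4-methylcyclohex-3-en-1-yl]ethan-1-one, via ketimine 13 (not isolated)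
Conditions: CH3Li (5 equiv), Et2O, –78 → 0 °C; then 2 M HCl, THF, 23 °C
Reagents that add atoms: methyllithium, [Li]C; water, O
Why: CH3Li adds twice to the tert-butyl ester (tertiary carbinol, later C5) and once to the nitrile (N-lithio ketimine, hydrolysed to the acetyl group, later C1), while the hindered tetrasubstituted vinyl bromide is not expected to undergo bromine–lithium exchange with CH3Li at low temperature.

**Step 8**
Reactants: 14 (1-[(1R)-3-bromo-1-(2-hydroxypropan-2-yl)-4-methylcyclohex-3-en-1-yl]ethan-1-one)
Product: 15 1-[(1S)-3-bromo-1-(2-chloropropan-2-yl)-4-methylcyclohex-3-en-1-yl]ethan-1-one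
Conditions: HCl (gas), CH2Cl2, 0 °C; crude product used at once
Reagents that add atoms: hydrogen chloride, Cl
Why: SN1 substitution of the tertiary alcohol by chloride, in which the quaternary neighbour carries no hydrogen so that no conjugated enone can form.

**Step 9**
Reactants: 16 ((trimethylsilyl)methylmagnesium chloride), 17 (acetic anhydride)
Product: 18 1-(trimethylsilyl)propan-2-one
Conditions: Et2O, –78 °C, addition of 16 to excess 17; then cold aq. NH4Cl
Reagents that add atoms: none
Why: Acylation of the Grignard reagent by the anhydride at low temperature with inverse addition stops at the ketone.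

**Step 10**
Reactants: 18 (1-(trimethylsilyl)propan-2-one)
Product: 20 trimethyl{[3-(trimethylsilyl)prop-1-en-2-yl]oxy}silane, via lithium enolate 19 (not isolated)
Conditions: LiN(i-Pr)2, THF, –78 °C; then Me3SiCl
Reagents that add atoms: chlorotrimethylsilane, C[Si](C)(C)Cl
Why: Kinetic deprotonation at the methyl group (away from silicon) and O-silylation give the terminal enol silane, an acetone α,α′-dianion equivalent.

**Step 11**
Reactants: 15 (1-[(1S)-3-bromo-1-(2-chloropropan-2-yl)-4-methylcyclohex-3-en-1-yl]ethan-1-one), 20 (trimethyl{[3-(trimethylsilyl)prop-1-en-2-yl]oxy}silane)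
Product: 23 (6R)-8-bromo-1,5,5,9-tetramethylspiro[5.5]undeca-1,8-dien-3-one, via silyl diketone 21 (not isolated), via ketol 22 (not isolated)
Conditions: 20 (1.5 equiv), TiCl4 (2.5 equiv), CH2Cl2, –78 → 23 °C; then TsOH·H2O (cat.), toluene, 60 °C on the crude ketol
Reagents that add atoms: none
Why: Proposed new method: TiCl4 ionises the tertiary C–Cl bond of 15 and the cation is trapped at the CH2 terminus of enol silane 20 (SN1 α-tert-alkylation of a silyl enol ether, Reetz type, the closest known reaction) to give α-silyl ketone 21, whose C–Si bond TiCl4 then converts into a titanium enolate located only at the former CH2Si carbon; this enolate adds to the TiCl4-activated acetyl group (intramolecular Mukaiyama-type aldol) and ketol 22 loses water to the conjugated enone. Ring A closes in the 6-(enolendo)-exo-trig mode. No stereocentre is created in 23, because the carbinol carbon of 22 becomes sp2, and the quaternary carbon of 15 takes no part, so its configuration is carried into the spiro atom. The step needs regioselectivity in the aldol (C2 must attack the acetyl carbon C1, instead of the acetyl methyl attacking the new ketone), which the substrate secures because the only enolate present is the one unmasked from the C–Si bond and no base is there to enolise the acetyl group. It also needs trapping of the cation to outrun 1,2-acyl shift, proton loss and retro-acylation: coordination of TiCl4 to the acetyl oxygen should lower its migratory aptitude, and an excess of the strongly nucleophilic 20 at –78 °C favours bimolecular capture. The tertiary chloride carbon and the acetyl carbon, both on the quaternary ring carbon, form the 1,3-dielectrophile that matches the 1,3-dinucleophile 20.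

**Step 12**
Reactants: 23 ((6R)-8-bromo-1,5,5,9-tetramethylspiro[5.5]undeca-1,8-dien-3-one)
Product: 25 (4S,6S)-4,8-dibromo-1,5,5,9-tetramethylspiro[5.5]undeca-1,8-dien-3-one, via lithium dienolate 24 (not isolated)
Conditions: LiN(i-Pr)2 (1.1 equiv), THF, –78 °C; then NBS, –78 °C
Reagents that add atoms: N-bromosuccinimide, BrN1C(=O)CCC1=O
Why: Kinetic deprotonation at C4 (α′) gives the cross-conjugated dienolate, which should be brominated at C4 on the ring-A face syn to C7 (the flatter, sp2-terminated arm of ring B) and anti to the puckered C10–C11 arm, so that the (4S) bromide is expected as the major epimer.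

**Step 13**
Reactants: 25 ((4S,6S)-4,8-dibromo-1,5,5,9-tetramethylspiro[5.5]undeca-1,8-dien-3-one)
Product: 26 (3S,4S,6S)-4,8-dibromo-1,5,5,9-tetramethylspiro[5.5]undeca-1,8-dien-3-ol
Conditions: (R)-2-methyl-CBS-oxazaborolidine (20 mol %), catecholborane (1.5 equiv), toluene, –78 °C; pH 7 buffer work-up
Reagents that add atoms: none
Why: Corey–Bakshi–Shibata reduction under catalyst control, in which the ketone binds with its bulky CHBr–CMe2 flank away from the catalyst and hydride is delivered to C3 from the face that carries the C4 bromine, which should give the (3S) alcohol trans to bromine without conjugate reduction.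

**Compound list**

1 | tert-butyl cyanoacetate | N#CCC(=O)OC(C)(C)C | starting material
2 | 1-bromobutan-2-one | CCC(=O)CBr | starting material
3 | tert-butyl 2-cyano-4-oxohexanoate (racemic) | CCC(=O)CC(C#N)C(=O)OC(C)(C)C | intermediate
4 | allyl bromide (3-bromoprop-1-ene) | C=CCBr | starting material
5 | tert-butyl (2S)-2-cyano-4-oxo-2-(prop-2-en-1-yl)hexanoate | CC(C)(C)OC(=O)[C@](C#N)(CC(=O)CC)CC=C | intermediate
6 | tert-butyl (2S)-2-cyano-4-oxo-2-[(1,2,4-trioxolan-3-yl)methyl]hexanoate (ozonide) | CC(C)(C)OC(=O)[C@](C#N)(CC(=O)CC)CC1OCOO1 | intermediate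
7 | tert-butyl (2S)-2-cyano-4-oxo-2-(2-oxoethyl)hexanoate | CC(C)(C)OC(=O)[C@](C#N)(CC(=O)CC)CC=O | intermediate
8 | tert-butyl (1S)-1-cyano-5-hydroxy-4-methyl-3-oxocyclohexane-1-carboxylate (ketol, mixture at C4 and C5) | CC(C)(C)OC(=O)[C@]1(C#N)CC(=O)C(C)C(O)C1 | intermediate
9 | tert-butyl (1S)-1-cyano-4-methyl-3-oxocyclohex-4-ene-1-carboxylate | CC(C)(C)OC(=O)[C@]1(C#N)CC(=O)C(C)=CC1 | intermediate
10 | lithium (5S)-5-(tert-butoxycarbonyl)-5-cyano-2-methylcyclohex-1-en-1-olate (lithium enolate) | CC(C)(C)OC(=O)[C@]1(C#N)CC(O[Li])=C(C)CC1 | intermediate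
11 | tert-butyl (1S)-1-cyano-4-methyl-3-[(trifluoromethanesulfonyl)oxy]cyclohex-3-ene-1-carboxylate | CC(C)(C)OC(=O)[C@]1(C#N)CC(OS(=O)(=O)C(F)(F)F)=C(C)CC1 | intermediate
12 | tert-butyl (1S)-3-bromo-1-cyano-4-methylcyclohex-3-ene-1-carboxylate | CC(C)(C)OC(=O)[C@]1(C#N)CC(Br)=C(C)CC1 | intermediate
13 | 2-[(1S)-3-bromo-1-ethanimidoyl-4-methylcyclohex-3-en-1-yl]propan-2-ol (ketimine) | CC(=N)[C@@]1(C(C)(C)O)CC(Br)=C(C)CC1 | intermediate
14 | 1-[(1R)-3-bromo-1-(2-hydroxypropan-2-yl)-4-methylcyclohex-3-en-1-yl]ethan-1-one | CC(=O)[C@@]1(C(C)(C)O)CC(Br)=C(C)CC1 | intermediate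
15 | 1-[(1S)-3-bromo-1-(2-chloropropan-2-yl)-4-methylcyclohex-3-en-1-yl]ethan-1-one | CC(=O)[C@@]1(C(C)(C)Cl)CC(Br)=C(C)CC1 | intermediate
16 | (trimethylsilyl)methylmagnesium chloride | C[Si](C)(C)C[Mg]Cl | starting material
17 | acetic anhydride | CC(=O)OC(C)=O | starting material
18 | 1-(trimethylsilyl)propan-2-one | CC(=O)C[Si](C)(C)C | intermediate
19 | lithium 3-(trimethylsilyl)prop-1-en-2-olate (lithium enolate) | [Li]OC(=C)C[Si](C)(C)C | intermediate
20 | trimethyl{[3-(trimethylsilyl)prop-1-en-2-yl]oxy}silane | C=C(O[Si](C)(C)C)C[Si](C)(C)C | intermediate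
21 | 1-[(1R)-3-bromo-4-methyl-1-[2-methyl-4-oxo-5-(trimethylsilyl)pentan-2-yl]cyclohex-3-en-1-yl]ethan-1-one (silyl diketone) | C[Si](C)(C)CC(=O)CC(C)(C)[C@]1(C(C)=O)CC(Br)=C(C)CC1 | intermediate
22 | (6R)-8-bromo-1-hydroxy-1,5,5,9-tetramethylspiro[5.5]undec-8-en-3-one (ketol, mixture at C1) | CC1(O)CC(=O)CC(C)(C)[C@]12CCC(C)=C(Br)C2 | intermediate
23 | (6R)-8-bromo-1,5,5,9-tetramethylspiro[5.5]undeca-1,8-dien-3-one | CC1=CC(=O)CC(C)(C)[C@]12CCC(C)=C(Br)C2 | intermediate
24 | lithium (6S)-8-bromo-1,5,5,9-tetramethylspiro[5.5]undeca-1,3,8-trien-3-olate (lithium dienolate) | CC1=CC(O[Li])=CC(C)(C)[C@]12CCC(C)=C(Br)C2 | intermediate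
25 | (4S,6S)-4,8-dibromo-1,5,5,9-tetramethylspiro[5.5]undeca-1,8-dien-3-one | CC1=CC(=O)[C@@H](Br)C(C)(C)[C@]12CCC(C)=C(Br)C2 | intermediate
26 | (3S,4S,6S)-4,8-dibromo-1,5,5,9-tetramethylspiro[5.5]undeca-1,8-dien-3-ol | CC1=C[C@H](O)[C@@H](Br)C(C)(C)[C@]12CCC(C)=C(Br)C2 | target

**Step count**

Total: 13 steps. Longest linear sequence: 11 steps (steps 1–8 and 11–13); steps 9 and 10 prepare reagent 20.

**Steps most likely to fail**

Step 11 (bears the label). After ionisation the tertiary cation may undergo acyl migration, proton loss or loss of an acylium ion faster than it is trapped, and the titanium enolate may close only slowly on the hindered ketone. The fallback uses known reactions only, sets out from 15 and comes back at 23. It keeps the SN1 alkylation, which has direct precedent with ketene silyl acetals, but closes the ring by a Claisen condensation and adds the C1 methyl last. Compound 15 is alkylated with 1-methoxy-1-(trimethylsilyloxy)ethene and ZnCl2 (cat.) in CH2Cl2 to the δ-keto ester methyl 3-[(1R)-1-acetyl-3-bromo-4-methylcyclohex-3-en-1-yl]-3-methylbutanoate F1. KOt-Bu in THF then condenses the acetyl methyl group onto the ester to give the spiro dione (6R)-8-bromo-5,5,9-trimethylspiro[5.5]undec-8-ene-1,3-dione F2. Methanol and TsOH convert the less hindered C3 carbonyl into the vinylogous ester (6R)-8-bromo-3-methoxy-5,5,9-trimethylspiro[5.5]undeca-2,8-dien-1-one F3. Addition of CH3Li with CeCl3 to the C1 carbonyl and treatment with aqueous HCl (Stork–Danheiser transposition) gives 23.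

Step 12. Deprotonation at the C1 methyl group may compete with deprotonation at C4, a second bromination may occur, and bromine may be delivered with poor facial selectivity or the C4 centre may epimerise through the enol. The fallback sets out from 23 and comes back at 26, introducing bromine and oxygen together by anti addition, so that steps 12 and 13 are both replaced. Compound 23 is condensed with TsNHNH2 to the tosylhydrazone N′-[(6R)-8-bromo-1,5,5,9-tetramethylspiro[5.5]undeca-1,8-dien-3-ylidene]-4-methylbenzenesulfonohydrazide F4. LiN(i-Pr)2 in THF (Shapiro-type elimination) gives the diene (6S)-8-bromo-1,5,5,9-tetramethylspiro[5.5]undeca-1,3,8-triene F5. NBS in aqueous acetone at 0 °C should place bromine on the terminal carbon C4 (the allyl cation is stabilised by the substituted end C1), and water should open the bromonium ion at allylic C3 anti to bromine, which gives 26.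

Step 13. The steric bias of ring A (hydride approach anti to the axial methyl on C5) may override catalyst control and give the cis bromohydrin, and base in the work-up may close the trans bromohydrin to an epoxide. The fallback sets out from 25 and comes back at 26. i-Bu2AlH in CH2Cl2 at –78 °C reduces 25 from the less hindered face to the cis alcohol (3R,4S,6S)-4,8-dibromo-1,5,5,9-tetramethylspiro[5.5]undeca-1,8-dien-3-ol F6. A Mitsunobu reaction with 4-nitrobenzoic acid, PPh3 and DIAD inverts C3 and gives (3S,4S,6S)-4,8-dibromo-1,5,5,9-tetramethylspiro[5.5]undeca-1,8-dien-3-yl 4-nitrobenzoate F7. i-Bu2AlH at –78 °C cleaves the ester without forming a free alkoxide at higher temperature and gives 26.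

**Further compounds**

F1 | step 11 | methyl 3-[(1R)-1-acetyl-3-bromo-4-methylcyclohex-3-en-1-yl]-3-methylbutanoate | COC(=O)CC(C)(C)[C@]1(C(C)=O)CC(Br)=C(C)CC1
F2 | step 11 | (6R)-8-bromo-5,5,9-trimethylspiro[5.5]undec-8-ene-1,3-dione | O=C1CC(=O)CC(C)(C)[C@]12CCC(C)=C(Br)C2
F3 | step 11 | (6R)-8-bromo-3-methoxy-5,5,9-trimethylspiro[5.5]undeca-2,8-dien-1-one | O=C1C=C(OC)CC(C)(C)[C@]12CCC(C)=C(Br)C2
F4 | step 12 | N′-[(6R)-8-bromo-1,5,5,9-tetramethylspiro[5.5]undeca-1,8-dien-3-ylidene]-4-methylbenzenesulfonohydrazide | CC1=CC(=NNS(=O)(=O)c3ccc(C)cc3)CC(C)(C)[C@]12CCC(C)=C(Br)C2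
F5 | step 12 | (6S)-8-bromo-1,5,5,9-tetramethylspiro[5.5]undeca-1,3,8-triene | CC1=CC=CC(C)(C)[C@]12CCC(C)=C(Br)C2
F6 | step 13 | (3R,4S,6S)-4,8-dibromo-1,5,5,9-tetramethylspiro[5.5]undeca-1,8-dien-3-ol | CC1=C[C@@H](O)[C@@H](Br)C(C)(C)[C@]12CCC(C)=C(Br)C2
F7 | step 13 | (3S,4S,6S)-4,8-dibromo-1,5,5,9-tetramethylspiro[5.5]undeca-1,8-dien-3-yl 4-nitrobenzoate | CC1=C[C@H](OC(=O)c3ccc(cc3)[N+](=O)[O-])[C@@H](Br)C(C)(C)[C@]12CCC(C)=C(Br)C2
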